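I began from slowness: Z releases Q with a mean life of 6.06 h, while Q meets the L charged within 0.118 h, so the release is the slower of the two at the start.

- Tuesday's: L 15 mM; Z 75 µM; time 30 h
- Sunday's: L 15 mM; Z 75 µM; time 50 h

    L + Q → E + J (k1 = 564 L mol⁻¹ h⁻¹)
    L + E → J + E, rate k2*[E]*[L] (k2 = 3670 L mol⁻¹ h⁻¹)
    Q → D (k3 = 3.11 × 10⁻⁴ h⁻¹)
    Q → G (k4 = 0.126 h⁻¹)
    Z → Q (k5 = 0.165 h⁻¹)

- the average divides the monomer in chains by the number of chains begun, living and dead together
- run time (Tuesday's): 30 h

- which of the two ends with the longer chains by the average number of monomer units in a chain (chains begun, living or dead) ("neither" if they lie within 10%) (Tuesday's / Sunday's / neither)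
- average number of monomer units in a chain (chains begun, living or dead) at the end, Tuesday's
- average number of monomer units in a chain (chains begun, living or dead) at the end, Sunday's

Tuesday's and Sunday's differ in time alone, so I looked for what sets the length. Once L is used, the length is L charged over chains begun. Q meets L or is lost, and the two ways run equally at the crossover amount of L, the loss constants over the capture constant, 0.224 mM.

The two charges had to be known well, for once L is used the length is their ratio, 200, divided by the share of Z that begins chains. The loss to D hardly counted, being 0.247% of the loss to G. I replaced the rising curve of E by its mean picture: the full charge, present after one mean life of Z. L then reached the crossover at 21.3 h. Doubling the crossover moved that by 2.52 h, since it stands under a logarithm. Doubling the growth constant gave 13.7 h and a length of 223.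

With the given constants, Z still held 2.96% at the crossover. I counted that as lost and committed to 206 for both flasks, as the crossover came before Tuesday's end. Q is also lost above the crossover, so I expected this to lie low.

The forecast said neither, with 217 for Tuesday's and 217 for Sunday's, holding that “Every initiator molecule starts one chain unless it is lost first”. Its length exceeded mine.

The simulation gave neither, with 217 for Tuesday's and 217 for Sunday's. In Tuesday's at 6.69 h, the half-life of Z was 4.2 h against 0.16 h for Q by capture, which makes the release the rate-limiting step of chain starting. In Tuesday's, L stood at 1.23 mM after 15.0 h, above the crossover, and at 0.0286 mM after 30.0 h, below it. Sunday's length moved by 21.7 at 67.3 µM or 84.7 µM of Z.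

In the neighbour flask, like Tuesday's but with 0.30 mM of Z, the same reckoning put the crossover at 9.88 h, with 19.6% of Z unreleased, and so a length of 62.2. The computed length was 76.4, again above the reckoning.

The constants were drawn at random within sensible limits; the rest is arithmetic.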